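## Structural features

The target is a branched tetraflavanoid built from three fisetinidol units (5-deoxy, resorcinol-type ring A, catechol ring B) and one (+)-catechin unit (phloroglucinol-type ring A). Unit 1 is bonded through C4 to C6 of unit 2, unit 2 through C4 to C6 of the catechin (unit 3), and unit 4 through C4 to C8 of the catechin, so ring A of unit 3 is fully substituted. Each fisetinidol carries the contiguous triad C2 (aryl), C3 (OH), C4 (aryl) in the 2,3-trans-3,4-trans arrangement (2R, 3S, 4α), and the catechin adds 2R,3S, giving eleven stereocentres in four similar heterocycles. Thirteen of the seventeen hydroxyls are phenolic and sensitive to air and base, the C4–aryl bonds are doubly benzylic and break in protic acid, and C2 of a free phenolic flavan can epimerise through a quinone methide, so the polyphenol can only be unmasked last and under neutral conditions. The real difficulty lies in the three crowded C4–aryl bonds: each must go to one defined position (C6 or C8 of unit 3, C6 and not C8 of unit 2) and each must be 4α. The 5-deoxy units resist this in an acid condensation, since their C4 cations are poorly stabilised and their ring A is a weak, unselective nucleophile. The key step exploits ring C of unit 2, where O1 and the hydroxyl oxygen sit on the neighbouring carbons C2 and C3: shifting O1 from C2 to C3 turns the chroman into a 2-(α-hydroxybenzyl)-2,3-dihydrobenzofuran whose C3 is the future C4 with unit 3 already attached. That five-membered isomer is reachable trans-selectively from an ortho-quinone methide.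

## Logic of the disconnections

35 to 34. The fifteen O–CH2Ph bonds are cut. All phenols stay masked until the end and every earlier compound is an oxidation-stable ether. The forward step must remove fifteen benzyl groups without cleaving the C2–O1 and C4–aryl bonds, which are benzylic as well.

34 to 33. The two acyl C–O bonds at C3 of units 1 and 4 are cut, because these oxygens arrive as acetate in the ring expansion. Nothing is gained in the skeleton. The demand is a methanolysis mild enough for a fully etherified tetraflavanoid.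

33 to 32. In units 1 and 4 the bonds O1–C2 and C3–OAc are cut and O1 is rejoined to C3. Two chromans with three stereocentres each become two trans-dihydrobenzofurans with a sulfonate on the exocyclic benzylic carbon. The forward step must run the oxiranium ring expansion at two sites with inversion at both carbons of each site.

32 to 31 to 30. The two S–O bonds and then the carbinol C–H bond of the unit 1 precursor are cut. The ketone is what the annulation delivers, and the neighbouring ring oxygen can steer the hydride. The reduction must give the (S)-carbinol and leave the carbinol already present untouched.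

30 to 27, 10 and 15. In the dihydrobenzofuran on unit 2 the ring bonds C2–C3 and O1–C2 are cut (the one-carbon unit of 15), together with the aryl–C3 bond to C6 of unit 2 (C3 is the formyl carbon of 10). Unit 1 thus reduces to the remaining aryl bromide and two building blocks that are already in hand. The forward step must metalate a substrate that carries a free carbinol and must control the face of one methide carbon by the reagent.

27 to 26. The carbinol C–H bond of the unit 4 precursor is cut. The reduction is needed in any case, and placing it here removes the only group that an organolithium reagent would attack in the next round.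

26 to 23, 10 and 15. The same three bonds are cut at the dihydrobenzofuran on C8 of unit 3. The two outer units are introduced in turn and not together, so that each coupling draws on one molecule of each building block and gives one defined, purifiable compound. The forward step must tell the two aryl bromides apart, which rests on the greater stability of the aryllithium flanked by two oxygens.

23 to 21 (through 22). The benzyl–O bond at C3 of unit 2 is exchanged for the acetyl–O bond. An ester would not survive the aryllithium chemistry that follows, and the ether joins the final hydrogenolysis.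

21 to 20. This is the key cut: O1–C2 and C3–OAc of unit 2 are cut and O1 is rejoined to C3. Ring C and its C2/C3 stereocentres reduce to a trans-dihydrobenzofuran that already carries unit 3 and both halogen handles. The forward step must open the oxiranium ion at the ring carbon and not at the benzylic one.

20 to 19 to 18. The S–O bond and then the carbinol C–H bond are cut. The demand is chloride-free sulfonylation and chelation-controlled reduction to the (S)-carbinol.

18 to 5, 9 and 15. The furan bonds C2–C3 and O1–C2 and the bond from C6 of unit 3 to C3 are cut. The catechin acts as the nucleophile, so the aldehyde partner can carry its own bromine untouched. The forward step needs a metalation at the C6 iodide that leaves the C8 bromide alone, and one chiral ylide that sets the sense at C3.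

5 to 4 to 3 to 2 to 1. The C6–I, C8–Br and five O–benzyl bonds are cut in turn. The two halogens differentiate C6 from C8. Bromination must prefer C8.

9 to 8 to 7 to 6, and 10 to 7. The carbonate C–O, C5–Br and 4-O–benzyl bonds are cut. One aldehyde serves all three rounds. The demands are selective alkylation of the 4-hydroxyl and bromination para to the free hydroxyl.

15 to 13 and 14, then 13 to 12 to 11. The N–C bond, the C–Br bond and two O–benzyl bonds are cut. Ring B with C2 and C3 of every fisetinidol unit comes from one acetophenone, and the alkaloid serves as a chiral leaving group.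

## Other disconnections considered

Alternative 1: The cut is at the three O1–C2 bonds of units 1, 2 and 4 at once, with C2 left as the methylene of a 4-hydroxy-3-benzyloxybenzyl group. The C3 oxygen and ring B would come from (R)-danshensu A2, whose carbinol centre has the right sense for C3. In the forward step Ag2O would oxidise the three para-alkylphenols to para-quinone methides, and each ring A phenol would add to its methide carbon in a 6-exo closure to give A1. In its favour, three rings would close in one operation, C3 would come from the chiral pool, and no acetate exchange would be needed. On endgame step economy and on the origin of C3 it is the better plan. Against it, all three triarylmethane C4 centres and their relation to C3 would have to be set on open chains with no ring to enforce trans. The oxidant would also meet three free ring A phenols and an electron-rich unit 3, and C2 would rest on thermodynamic control in three rings at once. Structurally, the hard part (the C4–aryl bonds) is moved rather than solved, whereas the chosen plan sets C4 on a ring where trans is enforced. Mechanistically, both plans end in the all-equatorial isomer, but the chosen plan backs this with a stereospecific double inversion. The shorter endgame of Alternative 1 has to be weighed against an open-chain precursor that would be longer to make.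

Alternative 2: The cut is at O1–C2 and C3–C4 of unit 4. In the forward step a chiral phosphoric acid would dehydrate the ortho-hydroxy diaryl carbinol A5 on C8 of the catechin unit to an ortho-quinone methide, and this would add the E-styrylsilane A4 in a [4+2] annulation to give A3. Tamao–Fleming oxidation would then turn the benzyldimethylsilyl group into the C3 hydroxyl with retention. In its favour, the six-membered ring is made directly, the E-alkene carries 2,3-trans into the product, and cycloadditions of ortho-quinone methides with styrenes are well known. On precedent for the ring-forming step and on steps per unit (two operations against four) it is the better plan. Against it, the 1,2-disubstituted vinylsilane is a hindered and only moderately nucleophilic partner for a methide carbon flanked by two benzyloxy groups. The catalyst would have to control both the face and the endo/exo sense. The acid needed to form the quinone methide is less attractive once acid-labile interflavanyl bonds are present. A silyl group at C3 is β to O1, so fluoride or peroxide activation could open the pyran by β-elimination. Structurally, it uses the same diaryl carbinol logic and the same halogen-based position control as the chosen plan, on which the two are equal. Mechanistically, it puts all three stereocentres into one transition state, whereas the chosen plan separates C4 (ylide) from C2 and C3 (two inversions).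

Alternative 3: The cut is at C3–C4 of unit 4. In the forward step Bu4NF would desilylate the diarylmethyl trimethylsilane A7, and the benzylic carbanion equivalent would add to the tethered (R)-α-aryloxy aldehyde in a 6-exo closure to give A6 with a free C3 hydroxyl. In its favour are neutral to basic conditions, direct delivery of the free C3 hydroxyl, and a short sequence. On protecting-group economy at C3 it is the better plan, and on ring-closure mode it is at least equal. Against it, the aldehyde α-carbon (the future C2) is benzylic and enolisable, so fluoride could racemise it or expel the phenoxide. A diarylmethyl anion bearing two alkoxy-rich rings is poorly stabilised, so protodesilylation could win. Neither the C4 centre nor the 3,4-trans relation has a controlling element beyond the cyclic transition state. Structurally, it keeps the position control of the chosen plan. Mechanistically, it trades two stereospecific displacements for an aldol-type closure of uncertain diastereoselectivity. It would be shorter only if that closure were selective.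

Key step: step 15

Remarks on the chemistry, made before the steps:
- Units are numbered as follows: unit 1 is the fisetinidol on C6 of unit 2, unit 2 the fisetinidol on C6 of the catechin, unit 3 the catechin, unit 4 the fisetinidol on C8 of the catechin. Bn is benzyl.
- The configurations of 20 and 21 follow from the mechanism (inversion at the exocyclic carbon and at ring C2 of the dihydrobenzofuran, no change at C3) and agree with unit 2 of 35: the (2R,3S) ring and the (S) sulfonate carbon map onto (2R,3S,4S).
- Four design choices are made for the key sequence. The annulation uses a chiral ammonium ylide, because an achiral ylide would give both trans diastereomers. The carbinol is made by chelation control, because only the (S)-epimer leads to the trans oxiranium ion. The sulfonate is made free of chloride and used cold. The C3 acetate is exchanged for a benzyl ether before any organolithium step.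
- The outer units are added in two rounds, unit 4 first and unit 1 second, and share the reduction, sulfonylation and ring expansion only from the second reduction onwards. The first ketone is reduced before the second metalation, and its carbinol is carried through that round as the alkoxide.
- Assumption: the quinidine-derived salt 15 delivers the (2R,3S) sense in the annulation. If a model quinone methide shows the opposite sense, the quinine-derived pseudoenantiomer is used in the same way.

Step 1
Reactants: 1 (+)-catechin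
Product: 2 5,7,3',4'-tetra-O-benzylcatechin
Conditions: BnBr, K2CO3, DMF, 0 °C → rt
Reagents that add atoms: benzyl bromide, BrCc1ccccc1
Why: Williamson etherification; K2CO3 deprotonates only the four phenols, so the secondary hydroxyl stays free and C2 and C3 are not touched.

Step 2
Reactants: 2 5,7,3',4'-tetra-O-benzylcatechin
Product: 3 3,5,7,3',4'-penta-O-benzylcatechin
Conditions: NaH, BnBr, Bu4NI (cat.), DMF, 0 °C → rt
Reagents that add atoms: benzyl bromide, BrCc1ccccc1
Why: Williamson etherification of the remaining secondary alcohol; with every phenol capped there is no quinone methide pathway by which C2 could epimerise.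

Step 3
Reactants: 3 3,5,7,3',4'-penta-O-benzylcatechin
Product: 4 8-bromo-penta-O-benzylcatechin
Conditions: NBS (1.0 equiv), CH2Cl2, −78 °C → 0 °C
Reagents that add atoms: N-bromosuccinimide, O=C1CCC(=O)N1Br
Why: Electrophilic aromatic bromination; in benzylated catechins C8 is the more reactive of the two free ring A positions, so one equivalent at low temperature should give the 8-bromide.

Step 4
Reactants: 4 8-bromo-penta-O-benzylcatechin
Product: 5 8-bromo-6-iodo-penta-O-benzylcatechin
Conditions: NIS, TFA (cat.), CH2Cl2–MeCN, 0 °C → rt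
Reagents that add atoms: N-iodosuccinimide, O=C1CCC(=O)N1I
Why: Electrophilic aromatic iodination at the only ring A position left; the iodide is chosen because it can later be exchanged for magnesium while the bromide stays.

Step 5
Reactants: 6 2,4-dihydroxybenzaldehyde
Product: 7 4-(benzyloxy)-2-hydroxybenzaldehyde
Conditions: BnBr (1.05 equiv), NaHCO3, KI (cat.), MeCN, 80 °C
Reagents that add atoms: benzyl bromide, BrCc1ccccc1
Why: Regioselective Williamson etherification; the 2-hydroxyl is tied up in a hydrogen bond to the formyl group, so a weak base alkylates the 4-hydroxyl.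

Step 6
Reactants: 7 4-(benzyloxy)-2-hydroxybenzaldehyde
Product: 8 4-(benzyloxy)-5-bromo-2-hydroxybenzaldehyde
Conditions: NBS, MeCN, 0 °C
Reagents that add atoms: N-bromosuccinimide, O=C1CCC(=O)N1Br
Why: Electrophilic aromatic bromination para to the free hydroxyl and ortho to the benzyloxy group; C3 between the two oxygens is the more hindered position.

Step 7
Reactants: 8 4-(benzyloxy)-5-bromo-2-hydroxybenzaldehyde
Product: 9 tert-butyl 5-(benzyloxy)-4-bromo-2-formylphenyl carbonate
Conditions: Boc2O, iPr2NEt, DMAP (cat.), THF, 0 °C → rt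
Reagents that add atoms: di-tert-butyl dicarbonate, CC(C)(C)OC(=O)OC(=O)OC(C)(C)C
Why: DMAP-catalysed O-acylation of the phenol; the aryl carbonate is the trigger for the later anionic formation of the quinone methide.

Step 8
Reactants: 7 4-(benzyloxy)-2-hydroxybenzaldehyde
Product: 10 tert-butyl 5-(benzyloxy)-2-formylphenyl carbonate
Conditions: Boc2O, iPr2NEt, DMAP (cat.), THF, 0 °C → rt
Reagents that add atoms: di-tert-butyl dicarbonate, CC(C)(C)OC(=O)OC(=O)OC(C)(C)C
Why: DMAP-catalysed O-acylation of the phenol, as in step 7, for the partner of units 1 and 4.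

Step 9
Reactants: 11 3',4'-dihydroxyacetophenone
Product: 12 3',4'-bis(benzyloxy)acetophenone
Conditions: BnBr, K2CO3, DMF, rt
Reagents that add atoms: benzyl bromide, BrCc1ccccc1
Why: Williamson etherification of both catechol hydroxyls.

Step 10
Reactants: 12 3',4'-bis(benzyloxy)acetophenone
Product: 13 2-bromo-1-[3,4-bis(benzyloxy)phenyl]ethanone
Conditions: CuBr2 (2 equiv), EtOAc–CHCl3, reflux
Reagents that add atoms: CuBr2, [Cu+2].[Br-].[Br-]
Why: α-Bromination of the aryl methyl ketone through its enol; CuBr2 should spare the electron-rich ring.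

Step 11
Reactants: 13 2-bromo-1-[3,4-bis(benzyloxy)phenyl]ethanone; 14 quinidine
Product: 15 N-{2-[3,4-bis(benzyloxy)phenyl]-2-oxoethyl}quinidinium bromide
Conditions: THF, rt, filtration of the salt
Reagents that add atoms: none
Why: Menshutkin quaternisation at the quinuclidine nitrogen, the more nucleophilic of the two nitrogens; the alkaloid becomes the chiral leaving group of the ylide.

Step 12
Reactants: 5 8-bromo-6-iodo-penta-O-benzylcatechin; 9 tert-butyl 5-(benzyloxy)-4-bromo-2-formylphenyl carbonate; 15 N-{2-[3,4-bis(benzyloxy)phenyl]-2-oxoethyl}quinidinium bromide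
Product: 18 (2R,3S)-2-[3,4-bis(benzyloxy)benzoyl]-6-benzyloxy-5-bromo-3-(8-bromo-penta-O-benzylcatechin-6-yl)-2,3-dihydrobenzofuran, via arylmagnesium chloride 16 (not isolated), via ortho-quinone methide 17 (not isolated)
Conditions: 5, iPrMgCl·LiCl (1.0 equiv), THF, −20 °C; added to 9 (1.2 equiv), THF, −78 → −20 °C; then 15, Cs2CO3, CH2Cl2, −20 °C → rt
Reagents that add atoms: none
Why: Iodine–magnesium exchange should be much faster at the aryl iodide than at the flanked aryl bromide, and the aryl Grignard reagent adds to the formyl group of 9; the alkoxide then takes over the Boc group and the magnesium phenoxide expels tert-butyl carbonate to give 17 (anionic Boc-transfer generation of an ortho-quinone methide). The ammonium ylide formed from 15 and Cs2CO3 adds to the methide carbon and the phenoxide displaces quinidine from the ylide carbon, a formal [4+1] annulation of an ammonium ylide with an ortho-quinone methide. Trans follows from the reversible betaine stage and the epimerisable carbon next to the ketone; the sense at C3 (S) is set by the chiral ammonium group, and C2 (R) follows from trans.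

Step 13
Reactants: 18 (2R,3S)-2-[3,4-bis(benzyloxy)benzoyl]-6-benzyloxy-5-bromo-3-(8-bromo-penta-O-benzylcatechin-6-yl)-2,3-dihydrobenzofuran
Product: 19 (S)-[3,4-bis(benzyloxy)phenyl][(2R,3S)-6-benzyloxy-5-bromo-3-(8-bromo-penta-O-benzylcatechin-6-yl)-2,3-dihydrobenzofuran-2-yl]methanol
Conditions: Zn(BH4)2, Et2O–CH2Cl2, −40 → 0 °C
Reagents that add atoms: none
Why: Chelation-controlled reduction of an α-alkoxy ketone (Cram chelate model): zinc bridges the carbonyl oxygen and the ring oxygen, and hydride arrives past the C2 hydrogen rather than past the C3 branch. This should give the (S)-carbinol, the epimer in which the ring oxygen can stand antiperiplanar to the leaving group while the aryl group is trans to C3.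

Step 14
Reactants: 19 (S)-[3,4-bis(benzyloxy)phenyl][(2R,3S)-6-benzyloxy-5-bromo-3-(8-bromo-penta-O-benzylcatechin-6-yl)-2,3-dihydrobenzofuran-2-yl]methanol
Product: 20 (2R,3S)-2-[(S)-α-(mesyloxy)-3,4-bis(benzyloxy)benzyl]-3-(8-bromo-penta-O-benzylcatechin-6-yl)-6-benzyloxy-5-bromo-2,3-dihydrobenzofuran
Conditions: Ms2O, Et3N, CH2Cl2, −40 °C; cold aq. NaHCO3 wash; used at once without chromatography
Reagents that add atoms: methanesulfonic anhydride, CS(=O)(=O)OS(C)(=O)=O
Why: O-Sulfonylation with retention at carbon; the anhydride is used instead of the chloride so that no chloride ion can displace the labile benzylic sulfonate and scramble its configuration.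

Step 15
Reactants: 20 (2R,3S)-2-[(S)-α-(mesyloxy)-3,4-bis(benzyloxy)benzyl]-3-(8-bromo-penta-O-benzylcatechin-6-yl)-6-benzyloxy-5-bromo-2,3-dihydrobenzofuran
Product: 21 6-bromo-7,3',4'-tri-O-benzylfisetinidol 3-acetate-(4α→6)-8-bromo-penta-O-benzylcatechin
Conditions: Zn(OAc)2 (5 equiv), AcOH–CH2Cl2 (1:3), 0 °C → rt
Reagents that add atoms: zinc diacetate, CC(=O)[O-].CC(=O)[O-].[Zn+2]; acetic acid, CC(=O)O
Why: Proposed new method: Zn(OAc)2 assists the departure of the mesylate while the ring oxygen of the dihydrobenzofuran attacks the benzylic carbon from the rear, giving a bicyclic oxiranium ion across the future C2 and C3; acetate then opens this ion at the non-benzylic carbon, anti to oxygen, so that O1–C2 and C3–OAc are made and the former ring O–C bond is broken. The closest known reaction type is the Zn(OAc)2-mediated expansion of tetrahydrofurfuryl sulfonates to 3-acyloxytetrahydropyrans, together with its reverse, the contraction of 2,3-trans-flavan-3-ol sulfonates; it has not been run on a 3-aryl-2,3-dihydrobenzofuran with a benzylic leaving group. Ring C is closed by ring expansion and not by a direct cyclisation: a 3-exo-tet closure of O1 onto the exocyclic carbon is followed by opening of the three-membered ring at the endocyclic carbon, which enlarges the five-membered ring by one atom. C2 is set by inversion at the (S)-sulfonate carbon, whose configuration comes from step 13, and should come out R with the aryl group equatorial. C3 is set by inversion at the former ring carbon C2, the acetate entering on the face trans to the C4 aryl group, while C4 is not touched, so the trans-dihydrobenzofuran maps onto the 2,3-trans-3,4-trans chroman. The step needs regioselectivity in the opening of the oxiranium ion: return of acetate at the benzylic carbon only restores a five-membered benzylic acetate, which zinc and acetic acid should re-ionise, whereas the secondary acetate of the chroman with three equatorial substituents should not, so the six-membered product collects. If ionisation runs ahead of participation, the open cation should still close to the trans-substituted oxiranium ion, the less strained of the two, so the stereospecific and the equilibrating pathways lead to the same isomer.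

Step 16
Reactants: 21 6-bromo-7,3',4'-tri-O-benzylfisetinidol 3-acetate-(4α→6)-8-bromo-penta-O-benzylcatechin
Product: 23 6-bromo-3,7,3',4'-tetra-O-benzylfisetinidol-(4α→6)-8-bromo-penta-O-benzylcatechin, via 3-hydroxy compound 22 (not isolated)
Conditions: NaOMe (cat.), MeOH–THF, rt; concentrate; then NaH, BnBr, Bu4NI (cat.), DMF, 0 °C → rt
Reagents that add atoms: benzyl bromide, BrCc1ccccc1
Why: Zemplén transesterification removes the acetate, and the alkoxide of 22 is then benzylated (Williamson etherification). The exchange is made because an ester would not survive the aryllithium of step 17; no stereocentre is touched.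

Step 17
Reactants: 23 6-bromo-3,7,3',4'-tetra-O-benzylfisetinidol-(4α→6)-8-bromo-penta-O-benzylcatechin; 10 tert-butyl 5-(benzyloxy)-2-formylphenyl carbonate; 15 N-{2-[3,4-bis(benzyloxy)phenyl]-2-oxoethyl}quinidinium bromide
Product: 26 mono-ketone carrying a (2R,3S)-2-[3,4-bis(benzyloxy)benzoyl]-6-benzyloxy-2,3-dihydrobenzofuran-3-yl group on C8 of unit 3 of the 6-bromo dimer, via 8-lithio compound 24 (not isolated), via ortho-quinone methide 25 (not isolated)
Conditions: n-BuLi (1.0 equiv), THF, −78 °C, 30 min; added to 10 (1.2 equiv), −78 °C; MgBr2·OEt2, −78 → −20 °C; then 15, Cs2CO3, CH2Cl2, −20 °C → rt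
Reagents that add atoms: none
Why: Bromine–lithium exchange with one equivalent of n-BuLi should settle on C8 of unit 3, where the carbanion is flanked by two ether oxygens and is the more stable of the two possible aryllithiums (aryllithium–aryl bromide equilibration favours it), while the bromide on unit 2 with a single ortho oxygen stays. Addition to the formyl group of 10, Boc transfer and magnesium-triggered loss of tert-butyl carbonate give 25 (anionic Boc-transfer generation of an ortho-quinone methide), and the ammonium ylide from 15 closes the dihydrobenzofuran in a formal [4+1] annulation. Trans follows from the reversible betaine stage and the sense at C3 from the chiral ammonium group, as in step 12.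

Step 18
Reactants: 26 mono-ketone
Product: 27 mono-carbinol with an (S)-configured aryl carbinol on the (2R,3S)-dihydrobenzofuran at C8 of unit 3
Conditions: Zn(BH4)2, Et2O–CH2Cl2, −40 → 0 °C
Reagents that add atoms: none
Why: Chelation-controlled reduction of the α-alkoxy ketone (Cram chelate model), as in step 13; it should give the (S)-carbinol and removes the ketone before the next organolithium step, the aryl bromide being inert.

Step 19
Reactants: 27 mono-carbinol; 10 tert-butyl 5-(benzyloxy)-2-formylphenyl carbonate; 15 N-{2-[3,4-bis(benzyloxy)phenyl]-2-oxoethyl}quinidinium bromide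
Product: 30 keto carbinol carrying a (2R,3S)-2-[3,4-bis(benzyloxy)benzoyl]-6-benzyloxy-2,3-dihydrobenzofuran-3-yl group on C6 of unit 2 beside the (S)-carbinol on C8 of unit 3, via dilithio compound 28 (not isolated), via ortho-quinone methide 29 (not isolated)
Conditions: MeLi (1.0 equiv), THF, −78 °C; n-BuLi (1.05 equiv), −78 °C; added to 10 (1.1 equiv), −78 °C; MgBr2·OEt2, −78 → −20 °C; then 15, Cs2CO3, CH2Cl2, −20 °C → rt
Reagents that add atoms: none
Why: MeLi first converts the carbinol into its lithium alkoxide without touching the aryl bromide, so that the bromine–lithium exchange with n-BuLi at C6 of unit 2 is not quenched by the hydroxyl proton; the alkoxide is inert to the operations that follow. Addition to the formyl group of 10, Boc transfer and loss of tert-butyl carbonate give 29, and the formal [4+1] annulation with the ammonium ylide from 15 closes the second trans-dihydrobenzofuran as in steps 12 and 17. The same chiral leaving group serves here because units 1 and 4 have the same absolute configuration.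

Step 20
Reactants: 30 keto carbinol
Product: 31 bis-carbinol with an (S)-configured aryl carbinol on each (2R,3S)-dihydrobenzofuran
Conditions: Zn(BH4)2, Et2O–CH2Cl2, −40 → 0 °C
Reagents that add atoms: none
Why: Chelation-controlled reduction (Cram chelate model) of the remaining α-alkoxy ketone, as in step 13; it should give the (S)-carbinol, and the carbinol already present is not affected.

Step 21
Reactants: 31 bis-carbinol
Product: 32 bis-mesylate of 31
Conditions: Ms2O, Et3N, CH2Cl2, −40 °C; cold aq. NaHCO3 wash; used at once without chromatography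
Reagents that add atoms: methanesulfonic anhydride, CS(=O)(=O)OS(C)(=O)=O
Why: Twofold O-sulfonylation with retention, chloride-free as in step 14.

Step 22
Reactants: 32 bis-mesylate
Product: 33 7,3',4'-tri-O-benzylfisetinidol 3-acetate-(4α→6)-3,7,3',4'-tetra-O-benzylfisetinidol-(4α→6)-[7,3',4'-tri-O-benzylfisetinidol 3-acetate-(4α→8)]-penta-O-benzylcatechin
Conditions: Zn(OAc)2 (10 equiv), AcOH–CH2Cl2 (1:3), 0 °C → rt
Reagents that add atoms: zinc diacetate, CC(=O)[O-].CC(=O)[O-].[Zn+2]; acetic acid, CC(=O)O
Why: Proposed new method: the oxiranium ring expansion of step 15 run at two sites, by participation of each furan oxygen at its (S)-mesylate carbon and opening by acetate at the former ring C2 with inversion; the closest known reaction type is the Zn(OAc)2-mediated expansion of tetrahydrofurfuryl sulfonates to 3-acyloxytetrahydropyrans. Each site should give the 2R,3S-configured 2,3-trans-3,4-trans chroman acetate for the reasons given in step 15, and the benzyl ether at C3 of unit 2 offers no leaving group that could take part.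

Step 23
Reactants: 33 diacetate
Product: 34 7,3',4'-tri-O-benzylfisetinidol-(4α→6)-3,7,3',4'-tetra-O-benzylfisetinidol-(4α→6)-[7,3',4'-tri-O-benzylfisetinidol-(4α→8)]-penta-O-benzylcatechin
Conditions: K2CO3 (cat.), MeOH–THF, rt
Reagents that add atoms: none
Why: Base-catalysed transesterification (methanolysis) of the two secondary acetates; it is done while all phenols are still etherified, so neither oxidation nor C2 epimerisation is possible.

Step 24
Reactants: 34 pentadeca-O-benzyl ether of the target
Product: 35 fisetinidol-(4α→6)-fisetinidol-(4α→6)-[fisetinidol-(4α→8)]-catechin (CNP0263622.1)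
Conditions: H2 (1 atm), Pd(OH)2/C, THF–MeOH–H2O, rt
Reagents that add atoms: none
Why: Catalytic hydrogenolysis of the fifteen benzyl ethers under neutral conditions; the ring C–O and C4–aryl bonds are benzylic too but hindered and should survive if hydrogen uptake is stopped at the calculated amount.

Compound list

1 | (+)-catechin, (2R,3S) | Oc1cc(O)c2c(c1)O[C@H](c1ccc(O)c(O)c1)[C@@H](O)C2 | starting material
2 | 5,7,3',4'-tetra-O-benzylcatechin, (2R,3S), free 3-OH | c1c(OCc5ccccc5)c2c(cc1OCc5ccccc5)O[C@H](c1ccc(OCc5ccccc5)c(OCc5ccccc5)c1)[C@@H](O)C2 | intermediate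
3 | 3,5,7,3',4'-penta-O-benzylcatechin, (2R,3S) | c1c(OCc5ccccc5)c2c(cc1OCc5ccccc5)O[C@H](c1ccc(OCc5ccccc5)c(OCc5ccccc5)c1)[C@@H](OCc5ccccc5)C2 | intermediate
4 | 8-bromo-penta-O-benzylcatechin, (2R,3S) | c1c(OCc5ccccc5)c2c(c(Br)c1OCc5ccccc5)O[C@H](c1ccc(OCc5ccccc5)c(OCc5ccccc5)c1)[C@@H](OCc5ccccc5)C2 | intermediate
5 | 8-bromo-6-iodo-penta-O-benzylcatechin, (2R,3S) | Ic1c(OCc5ccccc5)c2c(c(Br)c1OCc5ccccc5)O[C@H](c1ccc(OCc5ccccc5)c(OCc5ccccc5)c1)[C@@H](OCc5ccccc5)C2 | intermediate
6 | 2,4-dihydroxybenzaldehyde | O=Cc1ccc(O)cc1O | starting material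
7 | 4-(benzyloxy)-2-hydroxybenzaldehyde | O=Cc1ccc(OCc5ccccc5)cc1O | intermediate
8 | 4-(benzyloxy)-5-bromo-2-hydroxybenzaldehyde | O=Cc1cc(Br)c(OCc5ccccc5)cc1O | intermediate
9 | tert-butyl 5-(benzyloxy)-4-bromo-2-formylphenyl carbonate | O=Cc1cc(Br)c(OCc5ccccc5)cc1OC(=O)OC(C)(C)C | intermediate
10 | tert-butyl 5-(benzyloxy)-2-formylphenyl carbonate | O=Cc1ccc(OCc5ccccc5)cc1OC(=O)OC(C)(C)C | intermediate
11 | 3',4'-dihydroxyacetophenone | CC(=O)c1ccc(O)c(O)c1 | starting material
12 | 3',4'-bis(benzyloxy)acetophenone | CC(=O)c1ccc(OCc5ccccc5)c(OCc5ccccc5)c1 | intermediate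
13 | 2-bromo-1-[3,4-bis(benzyloxy)phenyl]ethanone | BrCC(=O)c1ccc(OCc5ccccc5)c(OCc5ccccc5)c1 | intermediate
14 | quinidine | COc1ccc2nccc([C@H](O)[C@H]3C[C@@H]4CCN3C[C@@H]4C=C)c2c1 | starting material
15 | N-{2-[3,4-bis(benzyloxy)phenyl]-2-oxoethyl}quinidinium bromide (quaternised at the quinuclidine nitrogen) | COc1ccc2nccc([C@H](O)[C@H]3C[C@@H]4CC[N+]3(CC(=O)c3ccc(OCc5ccccc5)c(OCc5ccccc5)c3)C[C@@H]4C=C)c2c1.[Br-] | intermediate
16 | (8-bromo-penta-O-benzylcatechin-6-yl)magnesium chloride | Cl[Mg]c1c(OCc5ccccc5)c2c(c(Br)c1OCc5ccccc5)O[C@H](c1ccc(OCc5ccccc5)c(OCc5ccccc5)c1)[C@@H](OCc5ccccc5)C2 | intermediate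
17 | (E)-3-(benzyloxy)-4-bromo-6-[(8-bromo-penta-O-benzylcatechin-6-yl)methylidene]cyclohexa-2,4-dien-1-one | O=C1C=C(OCc5ccccc5)C(Br)=C/C1=C\c1c(OCc5ccccc5)c2c(c(Br)c1OCc5ccccc5)O[C@H](c1ccc(OCc5ccccc5)c(OCc5ccccc5)c1)[C@@H](OCc5ccccc5)C2 | intermediate
18 | (2R,3S)-2-[3,4-bis(benzyloxy)benzoyl]-6-benzyloxy-5-bromo-3-(8-bromo-penta-O-benzylcatechin-6-yl)-2,3-dihydrobenzofuran (trans) | O=C(c1ccc(OCc5ccccc5)c(OCc5ccccc5)c1)[C@@H]1Oc2cc(OCc5ccccc5)c(Br)cc2[C@H]1c1c(OCc5ccccc5)c2c(c(Br)c1OCc5ccccc5)O[C@H](c1ccc(OCc5ccccc5)c(OCc5ccccc5)c1)[C@@H](OCc5ccccc5)C2 | intermediate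
19 | (S)-[3,4-bis(benzyloxy)phenyl][(2R,3S)-6-benzyloxy-5-bromo-3-(8-bromo-penta-O-benzylcatechin-6-yl)-2,3-dihydrobenzofuran-2-yl]methanol | O[C@@H](c1ccc(OCc5ccccc5)c(OCc5ccccc5)c1)[C@@H]1Oc2cc(OCc5ccccc5)c(Br)cc2[C@H]1c1c(OCc5ccccc5)c2c(c(Br)c1OCc5ccccc5)O[C@H](c1ccc(OCc5ccccc5)c(OCc5ccccc5)c1)[C@@H](OCc5ccccc5)C2 | intermediate
20 | (2R,3S)-2-[(S)-α-(mesyloxy)-3,4-bis(benzyloxy)benzyl]-3-(8-bromo-penta-O-benzylcatechin-6-yl)-6-benzyloxy-5-bromo-2,3-dihydrobenzofuran (trans) | CS(=O)(=O)O[C@@H](c1ccc(OCc5ccccc5)c(OCc5ccccc5)c1)[C@@H]1Oc2cc(OCc5ccccc5)c(Br)cc2[C@H]1c1c(OCc5ccccc5)c2c(c(Br)c1OCc5ccccc5)O[C@H](c1ccc(OCc5ccccc5)c(OCc5ccccc5)c1)[C@@H](OCc5ccccc5)C2 | intermediate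
21 | 6-bromo-7,3',4'-tri-O-benzylfisetinidol 3-acetate-(4α→6)-8-bromo-penta-O-benzylcatechin; unit 2 is (2R,3S,4S) | Brc1cc2c(cc1OCc5ccccc5)O[C@H](c1ccc(OCc5ccccc5)c(OCc5ccccc5)c1)[C@@H](OC(C)=O)[C@@H]2c1c(OCc5ccccc5)c2c(c(Br)c1OCc5ccccc5)O[C@H](c1ccc(OCc5ccccc5)c(OCc5ccccc5)c1)[C@@H](OCc5ccccc5)C2 | intermediate
22 | 6-bromo-7,3',4'-tri-O-benzylfisetinidol-(4α→6)-8-bromo-penta-O-benzylcatechin (free 3-OH on unit 2) | Brc1cc2c(cc1OCc5ccccc5)O[C@H](c1ccc(OCc5ccccc5)c(OCc5ccccc5)c1)[C@@H](O)[C@@H]2c1c(OCc5ccccc5)c2c(c(Br)c1OCc5ccccc5)O[C@H](c1ccc(OCc5ccccc5)c(OCc5ccccc5)c1)[C@@H](OCc5ccccc5)C2 | intermediate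
23 | 6-bromo-3,7,3',4'-tetra-O-benzylfisetinidol-(4α→6)-8-bromo-penta-O-benzylcatechin | Brc1cc2c(cc1OCc5ccccc5)O[C@H](c1ccc(OCc5ccccc5)c(OCc5ccccc5)c1)[C@@H](OCc5ccccc5)[C@@H]2c1c(OCc5ccccc5)c2c(c(Br)c1OCc5ccccc5)O[C@H](c1ccc(OCc5ccccc5)c(OCc5ccccc5)c1)[C@@H](OCc5ccccc5)C2 | intermediate
24 | 8-lithio compound: 23 with lithium in place of the bromine atom at C8 of unit 3 | Brc1cc2c(cc1OCc5ccccc5)O[C@H](c1ccc(OCc5ccccc5)c(OCc5ccccc5)c1)[C@@H](OCc5ccccc5)[C@@H]2c1c(OCc5ccccc5)c2c(c([Li])c1OCc5ccccc5)O[C@H](c1ccc(OCc5ccccc5)c(OCc5ccccc5)c1)[C@@H](OCc5ccccc5)C2 | intermediate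
25 | ortho-quinone methide: 23 with an (E)-[4-(benzyloxy)-6-oxocyclohexa-2,4-dien-1-ylidene]methyl group in place of the bromine atom at C8 of unit 3 | Brc1cc2c(cc1OCc5ccccc5)O[C@H](c1ccc(OCc5ccccc5)c(OCc5ccccc5)c1)[C@@H](OCc5ccccc5)[C@@H]2c1c(OCc5ccccc5)c2c(c(/C=C3\C=CC(OCc5ccccc5)=CC3=O)c1OCc5ccccc5)O[C@H](c1ccc(OCc5ccccc5)c(OCc5ccccc5)c1)[C@@H](OCc5ccccc5)C2 | intermediate
26 | mono-ketone: 6-bromo-3,7,3',4'-tetra-O-benzylfisetinidol-(4α→6)-penta-O-benzylcatechin carrying a (2R,3S)-trans-2-[3,4-bis(benzyloxy)benzoyl]-6-benzyloxy-2,3-dihydrobenzofuran-3-yl group on C8 of unit 3 | Brc1cc2c(cc1OCc5ccccc5)O[C@H](c1ccc(OCc5ccccc5)c(OCc5ccccc5)c1)[C@@H](OCc5ccccc5)[C@@H]2c1c(OCc5ccccc5)c2c(c([C@@H]3c4ccc(OCc5ccccc5)cc4O[C@H]3C(=O)c3ccc(OCc5ccccc5)c(OCc5ccccc5)c3)c1OCc5ccccc5)O[C@H](c1ccc(OCc5ccccc5)c(OCc5ccccc5)c1)[C@@H](OCc5ccccc5)C2 | intermediate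
27 | mono-carbinol: 26 with the ketone reduced to the (S)-configured aryl carbinol | Brc1cc2c(cc1OCc5ccccc5)O[C@H](c1ccc(OCc5ccccc5)c(OCc5ccccc5)c1)[C@@H](OCc5ccccc5)[C@@H]2c1c(OCc5ccccc5)c2c(c([C@@H]3c4ccc(OCc5ccccc5)cc4O[C@H]3[C@@H](O)c3ccc(OCc5ccccc5)c(OCc5ccccc5)c3)c1OCc5ccccc5)O[C@H](c1ccc(OCc5ccccc5)c(OCc5ccccc5)c1)[C@@H](OCc5ccccc5)C2 | intermediate
28 | dilithio compound: lithium alkoxide of 27 with lithium in place of the bromine atom at C6 of unit 2 | [Li]c1cc2c(cc1OCc5ccccc5)O[C@H](c1ccc(OCc5ccccc5)c(OCc5ccccc5)c1)[C@@H](OCc5ccccc5)[C@@H]2c1c(OCc5ccccc5)c2c(c([C@@H]3c4ccc(OCc5ccccc5)cc4O[C@H]3[C@@H](O[Li])c3ccc(OCc5ccccc5)c(OCc5ccccc5)c3)c1OCc5ccccc5)O[C@H](c1ccc(OCc5ccccc5)c(OCc5ccccc5)c1)[C@@H](OCc5ccccc5)C2 | intermediate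
29 | ortho-quinone methide: lithium alkoxide of 27 with an (E)-[4-(benzyloxy)-6-oxocyclohexa-2,4-dien-1-ylidene]methyl group in place of the bromine atom at C6 of unit 2 | O=C1C=C(OCc5ccccc5)C=C/C1=C\c1cc2c(cc1OCc5ccccc5)O[C@H](c1ccc(OCc5ccccc5)c(OCc5ccccc5)c1)[C@@H](OCc5ccccc5)[C@@H]2c1c(OCc5ccccc5)c2c(c([C@@H]3c4ccc(OCc5ccccc5)cc4O[C@H]3[C@@H](O[Li])c3ccc(OCc5ccccc5)c(OCc5ccccc5)c3)c1OCc5ccccc5)O[C@H](c1ccc(OCc5ccccc5)c(OCc5ccccc5)c1)[C@@H](OCc5ccccc5)C2 | intermediate
30 | keto carbinol: 27 with a (2R,3S)-trans-2-[3,4-bis(benzyloxy)benzoyl]-6-benzyloxy-2,3-dihydrobenzofuran-3-yl group in place of the bromine atom at C6 of unit 2 | O=C(c1ccc(OCc5ccccc5)c(OCc5ccccc5)c1)[C@@H]1Oc2cc(OCc5ccccc5)ccc2[C@H]1c1cc2c(cc1OCc5ccccc5)O[C@H](c1ccc(OCc5ccccc5)c(OCc5ccccc5)c1)[C@@H](OCc5ccccc5)[C@@H]2c1c(OCc5ccccc5)c2c(c([C@@H]3c4ccc(OCc5ccccc5)cc4O[C@H]3[C@@H](O)c3ccc(OCc5ccccc5)c(OCc5ccccc5)c3)c1OCc5ccccc5)O[C@H](c1ccc(OCc5ccccc5)c(OCc5ccccc5)c1)[C@@H](OCc5ccccc5)C2 | intermediate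
31 | bis-carbinol: 30 with the ketone reduced to the (S)-configured aryl carbinol | O[C@@H](c1ccc(OCc5ccccc5)c(OCc5ccccc5)c1)[C@@H]1Oc2cc(OCc5ccccc5)ccc2[C@H]1c1cc2c(cc1OCc5ccccc5)O[C@H](c1ccc(OCc5ccccc5)c(OCc5ccccc5)c1)[C@@H](OCc5ccccc5)[C@@H]2c1c(OCc5ccccc5)c2c(c([C@@H]3c4ccc(OCc5ccccc5)cc4O[C@H]3[C@@H](O)c3ccc(OCc5ccccc5)c(OCc5ccccc5)c3)c1OCc5ccccc5)O[C@H](c1ccc(OCc5ccccc5)c(OCc5ccccc5)c1)[C@@H](OCc5ccccc5)C2 | intermediate
32 | bis-mesylate: 31 with both carbinols as methanesulfonates, (S) at each sulfonate carbon | CS(=O)(=O)O[C@@H](c1ccc(OCc5ccccc5)c(OCc5ccccc5)c1)[C@@H]1Oc2cc(OCc5ccccc5)ccc2[C@H]1c1cc2c(cc1OCc5ccccc5)O[C@H](c1ccc(OCc5ccccc5)c(OCc5ccccc5)c1)[C@@H](OCc5ccccc5)[C@@H]2c1c(OCc5ccccc5)c2c(c([C@@H]3c4ccc(OCc5ccccc5)cc4O[C@H]3[C@@H](OS(C)(=O)=O)c3ccc(OCc5ccccc5)c(OCc5ccccc5)c3)c1OCc5ccccc5)O[C@H](c1ccc(OCc5ccccc5)c(OCc5ccccc5)c1)[C@@H](OCc5ccccc5)C2 | intermediate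
33 | 7,3',4'-tri-O-benzylfisetinidol 3-acetate-(4α→6)-3,7,3',4'-tetra-O-benzylfisetinidol-(4α→6)-[7,3',4'-tri-O-benzylfisetinidol 3-acetate-(4α→8)]-penta-O-benzylcatechin | c5ccccc5COc1ccc2c(c1)O[C@H](c1ccc(OCc5ccccc5)c(OCc5ccccc5)c1)[C@@H](OC(C)=O)[C@@H]2c1cc2c(cc1OCc5ccccc5)O[C@H](c1ccc(OCc5ccccc5)c(OCc5ccccc5)c1)[C@@H](OCc5ccccc5)[C@@H]2c1c(OCc5ccccc5)c2c(c([C@@H]3c4ccc(OCc5ccccc5)cc4O[C@H](c4ccc(OCc5ccccc5)c(OCc5ccccc5)c4)[C@H]3OC(C)=O)c1OCc5ccccc5)O[C@H](c1ccc(OCc5ccccc5)c(OCc5ccccc5)c1)[C@@H](OCc5ccccc5)C2 | intermediate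
34 | pentadeca-O-benzyl ether of the target with free 3-OH on units 1 and 4 | c5ccccc5COc1ccc2c(c1)O[C@H](c1ccc(OCc5ccccc5)c(OCc5ccccc5)c1)[C@@H](O)[C@@H]2c1cc2c(cc1OCc5ccccc5)O[C@H](c1ccc(OCc5ccccc5)c(OCc5ccccc5)c1)[C@@H](OCc5ccccc5)[C@@H]2c1c(OCc5ccccc5)c2c(c([C@@H]3c4ccc(OCc5ccccc5)cc4O[C@H](c4ccc(OCc5ccccc5)c(OCc5ccccc5)c4)[C@H]3O)c1OCc5ccccc5)O[C@H](c1ccc(OCc5ccccc5)c(OCc5ccccc5)c1)[C@@H](OCc5ccccc5)C2 | intermediate
35 | fisetinidol-(4α→6)-fisetinidol-(4α→6)-[fisetinidol-(4α→8)]-catechin, CNP0263622.1 | Oc1ccc2c(c1)O[C@H](c1ccc(O)c(O)c1)[C@@H](O)[C@@H]2c1cc2c(cc1O)O[C@H](c1ccc(O)c(O)c1)[C@@H](O)[C@@H]2c1c(O)c2c(c([C@@H]3c4ccc(O)cc4O[C@H](c4ccc(O)c(O)c4)[C@H]3O)c1O)O[C@H](c1ccc(O)c(O)c1)[C@@H](O)C2 | target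

Total step count: 24 steps.
Longest linear sequence: 17 steps (1 → 2 → 3 → 4 → 5 → 18 → 19 → 20 → 21 → 23 → 26 → 27 → 30 → 31 → 32 → 33 → 34 → 35, that is steps 1–4 and 12–24).

Steps least certain to work

Step 15 (key step, new method). The most likely failure is that the electron-rich benzylic sulfonate ionises before the ring oxygen takes part. The open cation could then be lost by hydride shift and proton loss toward an aromatic benzofuran, or be captured by a neighbouring benzyl ether oxygen. Acetate return at the benzylic carbon could also dominate without the five-membered acetate re-ionising. The fallback is the known Lewis-acid condensation of a flavan-3,4-diol with a nucleophilic ring A. It sets out from 4 and returns at 22. (+)-Fustin F1 is benzylated (BnBr, K2CO3, DMF) to 7,3',4'-tri-O-benzylfustin F2. This is reduced with NaBH4 (MeOH–THF, 0 °C) to the (2R,3S,4R)-flavan-3,4-diol F3, which is brominated with NBS to the 6-bromo diol F4. The bromine both supplies the handle for unit 1 and blocks self-condensation. F4 is ionised at C4 with BF3·OEt2 or TMSOTf in CH2Cl2 at −78 → 0 °C in the presence of 4, whose only free nucleophilic position is C6. Attack anti to the C3 substituent should give mainly the 4α product 22, which is benzylated as in the second stage of step 16 to give 23.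

Step 22 (new method, two sites). The failure modes of step 15 would occur twice on one molecule, and the site on C8 of unit 3 is the more crowded. The fallback uses the same known condensation. It sets out from 23 and returns at 35. Compound 23 is treated with n-BuLi (2.5 equiv) at −78 °C and then MeOH to give the debrominated dimer F5. F5 is condensed with the 6-bromo diol F4 (2.5 equiv, TMSOTf, CH2Cl2, −78 → 0 °C) at C8 of unit 3 and at C6 of unit 2 to give the dibromide F6. The conditions of step 24 with added Et3N then remove the two aryl bromines together with the benzyl groups to give 35. Selectivity between C6 and C8 of unit 2 is the weak point of this fallback.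

Step 12. The methide carbon of 17 is flanked by a twisted aryl group with two ortho benzyloxy groups. Addition of the ylide may therefore be slow enough for the quinone methide to oligomerise, or the chiral ammonium group may discriminate the two faces poorly. The fallback separates the operations and replaces reagent control by separation of diastereomers. It sets out from 5, 8 and 13 and returns at 18. Compound 8 is silylated (TBSCl, imidazole) to 4-(benzyloxy)-5-bromo-2-(tert-butyldimethylsilyloxy)benzaldehyde F7. The Grignard reagent 16 made from 5 is added to F7, and Bu4NF then frees the ortho-hydroxy diaryl carbinol F8. Compound 13 with dimethyl sulfide gives the sulfonium bromide F9, and aqueous K2CO3 gives the stable dimethylsulfonium ylide F10. F8 and F10 with catalytic diphenyl phosphate in CH2Cl2 undergo the known acid-catalysed [4+1] annulation. The two trans products are diastereomers because of unit 3 and are separated by chromatography to give 18.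

Step 17. The exchange may discriminate the two aryl bromides incompletely, which would give regioisomeric mono-adducts and some bis-adduct, or the hindered aryllithium may be protonated before it adds. The fallback needs no site selectivity and reverses the polarity at both sites at once. It sets out from 23 and returns at 31. Compound 23 is treated with excess n-BuLi and then DMF to give the dialdehyde F11. 5-(Benzyloxy)-2-bromophenol F12 is converted with two equivalents of n-BuLi into its O,C-dilithio form, which is added in excess to F11 to give the bis(ortho-hydroxy diaryl carbinol) F13. Acid-catalysed [4+1] annulation of F13 with the ylide F10 (diphenyl phosphate, CH2Cl2) gives the bis-ketone F14 after chromatographic separation from its diastereomers, and Zn(BH4)2 as in step 13 reduces both ketones to give 31.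

Step 19. The new aryllithium may be quenched by hydroxyl protons if the deprotonation is incomplete, or the resident alkoxide may capture a Boc group from 10 and so consume the aldehyde partner. The fallback removes the alkoxide from the step by a protecting group. It sets out from 27 and returns at 31. Compound 27 is silylated (Et3SiCl, imidazole, DMF) to the triethylsilyl ether F15. F15 is carried through the exchange with n-BuLi alone, the addition to 10 and the annulation with 15 to give the silylated ketone F16. Zn(BH4)2 reduces F16 to the silylated carbinol F17, and Bu4NF buffered with AcOH removes the silyl group to give 31.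

Step 13 (and likewise steps 18 and 20). The aryl ether oxygen is a weak donor, so non-chelated delivery of hydride (polar Felkin–Anh) may compete. That would give the epimeric carbinol, which would lead to the cis oxiranium ion and a 2,3-cis chroman. The fallback is reagent control by Corey–Bakshi–Shibata reduction with a 2-methyl-oxazaborolidine and catecholborane in toluene at −78 °C, the enantiomer of the catalyst being chosen so that the aryl group as the large substituent leads to the (S)-carbinol. It sets out from 18 and returns at 19 (from 26 to 27 and from 30 to 31 in the later rounds) and makes no new compound.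

Further compounds

F1 | step 15 | (+)-fustin, (2R,3R) | Oc1ccc2c(c1)O[C@H](c1ccc(O)c(O)c1)[C@@H](O)C2=O
F2 | step 15 | 7,3',4'-tri-O-benzylfustin, (2R,3R) | c5ccccc5COc1ccc2c(c1)O[C@H](c1ccc(OCc5ccccc5)c(OCc5ccccc5)c1)[C@@H](O)C2=O
F3 | step 15 | (2R,3S,4R)-7,3',4'-tri-O-benzylflavan-3,4-diol (2,3-trans-3,4-trans) | c5ccccc5COc1ccc2c(c1)O[C@H](c1ccc(OCc5ccccc5)c(OCc5ccccc5)c1)[C@@H](O)[C@@H]2O
F4 | step 15 | (2R,3S,4R)-6-bromo-7,3',4'-tri-O-benzylflavan-3,4-diol | c5ccccc5COc1c(Br)cc2c(c1)O[C@H](c1ccc(OCc5ccccc5)c(OCc5ccccc5)c1)[C@@H](O)[C@@H]2O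
F5 | step 22 | 3,7,3',4'-tetra-O-benzylfisetinidol-(4α→6)-penta-O-benzylcatechin | c1cc2c(cc1OCc5ccccc5)O[C@H](c1ccc(OCc5ccccc5)c(OCc5ccccc5)c1)[C@@H](OCc5ccccc5)[C@@H]2c1c(OCc5ccccc5)c2c(cc1OCc5ccccc5)O[C@H](c1ccc(OCc5ccccc5)c(OCc5ccccc5)c1)[C@@H](OCc5ccccc5)C2
F6 | step 22 | 34 with bromine at C6 of units 1 and 4 | c5ccccc5COc1c(Br)cc2c(c1)O[C@H](c1ccc(OCc5ccccc5)c(OCc5ccccc5)c1)[C@@H](O)[C@@H]2c1cc2c(cc1OCc5ccccc5)O[C@H](c1ccc(OCc5ccccc5)c(OCc5ccccc5)c1)[C@@H](OCc5ccccc5)[C@@H]2c1c(OCc5ccccc5)c2c(c([C@@H]3c4cc(Br)c(OCc5ccccc5)cc4O[C@H](c4ccc(OCc5ccccc5)c(OCc5ccccc5)c4)[C@H]3O)c1OCc5ccccc5)O[C@H](c1ccc(OCc5ccccc5)c(OCc5ccccc5)c1)[C@@H](OCc5ccccc5)C2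
F7 | step 12 | 4-(benzyloxy)-5-bromo-2-(tert-butyldimethylsilyloxy)benzaldehyde | O=Cc1cc(Br)c(OCc5ccccc5)cc1O[Si](C)(C)C(C)(C)C
F8 | step 12 | [4-(benzyloxy)-5-bromo-2-hydroxyphenyl](8-bromo-penta-O-benzylcatechin-6-yl)methanol, both carbinol epimers | OC(c1cc(Br)c(OCc5ccccc5)cc1O)c1c(OCc5ccccc5)c2c(c(Br)c1OCc5ccccc5)O[C@H](c1ccc(OCc5ccccc5)c(OCc5ccccc5)c1)[C@@H](OCc5ccccc5)C2
F9 | step 12 | {2-[3,4-bis(benzyloxy)phenyl]-2-oxoethyl}dimethylsulfonium bromide | C[S+](C)CC(=O)c1ccc(OCc5ccccc5)c(OCc5ccccc5)c1.[Br-]
F10 | step 12 | dimethylsulfonium 2-[3,4-bis(benzyloxy)phenyl]-2-oxoethanide | C[S+](C)[CH-]C(=O)c1ccc(OCc5ccccc5)c(OCc5ccccc5)c1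
F11 | step 17 | dialdehyde: 23 with a formyl group in place of each bromine atom | O=Cc1cc2c(cc1OCc5ccccc5)O[C@H](c1ccc(OCc5ccccc5)c(OCc5ccccc5)c1)[C@@H](OCc5ccccc5)[C@@H]2c1c(OCc5ccccc5)c2c(c(C=O)c1OCc5ccccc5)O[C@H](c1ccc(OCc5ccccc5)c(OCc5ccccc5)c1)[C@@H](OCc5ccccc5)C2
F12 | step 17 | 5-(benzyloxy)-2-bromophenol | Oc1cc(OCc5ccccc5)ccc1Br
F13 | step 17 | bis(ortho-hydroxy diaryl carbinol): 23 with a [4-(benzyloxy)-2-hydroxyphenyl](hydroxy)methyl group in place of each bromine atom, carbinol epimers | OC(c1ccc(OCc5ccccc5)cc1O)c1cc2c(cc1OCc5ccccc5)O[C@H](c1ccc(OCc5ccccc5)c(OCc5ccccc5)c1)[C@@H](OCc5ccccc5)[C@@H]2c1c(OCc5ccccc5)c2c(c(C(O)c3ccc(OCc5ccccc5)cc3O)c1OCc5ccccc5)O[C@H](c1ccc(OCc5ccccc5)c(OCc5ccccc5)c1)[C@@H](OCc5ccccc5)C2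
F14 | step 17 | bis-ketone: 23 with a (2R,3S)-trans-2-[3,4-bis(benzyloxy)benzoyl]-6-benzyloxy-2,3-dihydrobenzofuran-3-yl group in place of each bromine atom | O=C(c1ccc(OCc5ccccc5)c(OCc5ccccc5)c1)[C@@H]1Oc2cc(OCc5ccccc5)ccc2[C@H]1c1cc2c(cc1OCc5ccccc5)O[C@H](c1ccc(OCc5ccccc5)c(OCc5ccccc5)c1)[C@@H](OCc5ccccc5)[C@@H]2c1c(OCc5ccccc5)c2c(c([C@@H]3c4ccc(OCc5ccccc5)cc4O[C@H]3C(=O)c3ccc(OCc5ccccc5)c(OCc5ccccc5)c3)c1OCc5ccccc5)O[C@H](c1ccc(OCc5ccccc5)c(OCc5ccccc5)c1)[C@@H](OCc5ccccc5)C2
F15 | step 19 | triethylsilyl ether of 27 | Brc1cc2c(cc1OCc5ccccc5)O[C@H](c1ccc(OCc5ccccc5)c(OCc5ccccc5)c1)[C@@H](OCc5ccccc5)[C@@H]2c1c(OCc5ccccc5)c2c(c([C@@H]3c4ccc(OCc5ccccc5)cc4O[C@H]3[C@@H](O[Si](CC)(CC)CC)c3ccc(OCc5ccccc5)c(OCc5ccccc5)c3)c1OCc5ccccc5)O[C@H](c1ccc(OCc5ccccc5)c(OCc5ccccc5)c1)[C@@H](OCc5ccccc5)C2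
F16 | step 19 | triethylsilyl ether of 30 | O=C(c1ccc(OCc5ccccc5)c(OCc5ccccc5)c1)[C@@H]1Oc2cc(OCc5ccccc5)ccc2[C@H]1c1cc2c(cc1OCc5ccccc5)O[C@H](c1ccc(OCc5ccccc5)c(OCc5ccccc5)c1)[C@@H](OCc5ccccc5)[C@@H]2c1c(OCc5ccccc5)c2c(c([C@@H]3c4ccc(OCc5ccccc5)cc4O[C@H]3[C@@H](O[Si](CC)(CC)CC)c3ccc(OCc5ccccc5)c(OCc5ccccc5)c3)c1OCc5ccccc5)O[C@H](c1ccc(OCc5ccccc5)c(OCc5ccccc5)c1)[C@@H](OCc5ccccc5)C2
F17 | step 19 | 31 with the carbinol of the unit 4 precursor as its triethylsilyl ether | O[C@@H](c1ccc(OCc5ccccc5)c(OCc5ccccc5)c1)[C@@H]1Oc2cc(OCc5ccccc5)ccc2[C@H]1c1cc2c(cc1OCc5ccccc5)O[C@H](c1ccc(OCc5ccccc5)c(OCc5ccccc5)c1)[C@@H](OCc5ccccc5)[C@@H]2c1c(OCc5ccccc5)c2c(c([C@@H]3c4ccc(OCc5ccccc5)cc4O[C@H]3[C@@H](O[Si](CC)(CC)CC)c3ccc(OCc5ccccc5)c(OCc5ccccc5)c3)c1OCc5ccccc5)O[C@H](c1ccc(OCc5ccccc5)c(OCc5ccccc5)c1)[C@@H](OCc5ccccc5)C2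
F0 | step 13 | none | none
A1 | alternative 1 | tetradeca-O-benzyl ether of the target with free 4'-hydroxyls on units 1, 2 and 4 | c5ccccc5COc1ccc2c(c1)O[C@H](c1ccc(O)c(OCc5ccccc5)c1)[C@@H](OCc5ccccc5)[C@@H]2c1cc2c(cc1OCc5ccccc5)O[C@H](c1ccc(O)c(OCc5ccccc5)c1)[C@@H](OCc5ccccc5)[C@@H]2c1c(OCc5ccccc5)c2c(c([C@@H]3c4ccc(OCc5ccccc5)cc4O[C@H](c4ccc(O)c(OCc5ccccc5)c4)[C@H]3OCc5ccccc5)c1OCc5ccccc5)O[C@H](c1ccc(OCc5ccccc5)c(OCc5ccccc5)c1)[C@@H](OCc5ccccc5)C2
A2 | alternative 1 | (R)-danshensu, (R)-3-(3,4-dihydroxyphenyl)-2-hydroxypropanoic acid | OC(=O)[C@H](O)Cc1ccc(O)c(O)c1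
A3 | alternative 2 | perbenzylated fisetinidol-(4α→8)-catechin with benzyldimethylsilyl in place of the C3 hydroxyl of unit 4 | c1c(OCc5ccccc5)c2c(c([C@@H]3c4ccc(OCc5ccccc5)cc4O[C@H](c4ccc(OCc5ccccc5)c(OCc5ccccc5)c4)[C@H]3[Si](C)(C)Cc5ccccc5)c1OCc5ccccc5)O[C@H](c1ccc(OCc5ccccc5)c(OCc5ccccc5)c1)[C@@H](OCc5ccccc5)C2
A4 | alternative 2 | (E)-benzyl{2-[3,4-bis(benzyloxy)phenyl]ethenyl}dimethylsilane | C[Si](C)(Cc1ccccc1)/C=C/c1ccc(OCc2ccccc2)c(OCc2ccccc2)c1
A5 | alternative 2 | [4-(benzyloxy)-2-hydroxyphenyl](penta-O-benzylcatechin-8-yl)methanol, carbinol epimers | c1c(OCc5ccccc5)c2c(c(C(O)c3ccc(OCc5ccccc5)cc3O)c1OCc5ccccc5)O[C@H](c1ccc(OCc5ccccc5)c(OCc5ccccc5)c1)[C@@H](OCc5ccccc5)C2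
A6 | alternative 3 | 7,3',4'-tri-O-benzylfisetinidol-(4α→8)-penta-O-benzylcatechin with free C3 hydroxyl on unit 4 | c1c(OCc5ccccc5)c2c(c([C@@H]3c4ccc(OCc5ccccc5)cc4O[C@H](c4ccc(OCc5ccccc5)c(OCc5ccccc5)c4)[C@H]3O)c1OCc5ccccc5)O[C@H](c1ccc(OCc5ccccc5)c(OCc5ccccc5)c1)[C@@H](OCc5ccccc5)C2
A7 | alternative 3 | (R)-2-[3,4-bis(benzyloxy)phenyl]-2-{5-(benzyloxy)-2-[(penta-O-benzylcatechin-8-yl)(trimethylsilyl)methyl]phenoxy}acetaldehyde, epimers at the silyl-bearing carbon | c1c(OCc5ccccc5)c2c(c(C([Si](C)(C)C)c3ccc(OCc5ccccc5)cc3O[C@H](c3ccc(OCc5ccccc5)c(OCc5ccccc5)c3)C=O)c1OCc5ccccc5)O[C@H](c1ccc(OCc5ccccc5)c(OCc5ccccc5)c1)[C@@H](OCc5ccccc5)C2
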